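Readings and results stem from a simulated flask for substances that don't exist; scatter was added.

The question for the ochre flask was what it still held at 5.0 d that a remedy could turn into J.

| flask | X | G | temperature | remark | time |
|---|---|---|---|---|---|
| ochre | 10 mM | 10 mM | 50 °C | the very flask that is asked about, followed so far |  |
| amber | 10 mM | 5 mM | 50 °C | run made earlier |  |
| flask | 10 mM | 10.0 mM | 50 °C |  | 5.0 d |

| ochre: time / h | ochre: J / % | amber: time / h | amber: J / % |
|---|---|---|---|
| 8.00 | 12.6 | 0.833 | 0 |
| 12.0 | 17.3 | 1.33 | 1.3 |
| 20.0 | 22.4 | 2.00 | 0.8 |
| 40.0 | 26.2 | 4.00 | 3.8 |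
| 60.0 | 27.4 | 6.00 | 6.5 |
| 96.0 | 29.1 | 10.0 | 10.0 |

(readings scatter by 0.5 percentage points)

1. J, in percent of the X first charged, at 5.0 d
2. the remedy with the largest gain of J, or "none" below 2 percentage points (east / south-east / north-east / west / none)
3. J present, with what was taken out counted in, in percent of the X first charged, after north-east
4. J present, with what was taken out counted in, in percent of the X first charged, after west

- east: at 5.0 d take out 90% of the J then present, then wait 10 d
- south-east: at 5.0 d add G, 50.0% of the amount charged, then wait 10 d
- north-east: at 5.0 d raise the temperature by 25 K, then wait 10 d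
- west: change nothing and wait 10 d more

- J that was removed still counts
- candidate steps: X + G <-> D; G + Z -> J; X -> Z; G + L <-> E; Z -> L
- additions bring no volume worth counting
- the earlier runs do not show what temperature does; that part of a forecast is a guess

I began with the rate of J in ochre. Between 20.0 h and 40.0 h the charge gained J at 0.00190 h⁻¹, and from there to 96.0 h at 5.18 × 10⁻⁴ h⁻¹. I treated this fading as a pseudo-first-order decay. Between the middles of those spans the two rates give a decay constant of 0.0342 h⁻¹.

Dividing a rate by that constant removes time and leaves the J still to come. Carried forward to 5.0 d, this tail was 0.26 percentage points. The same division at 96.0 h gave 0.58 points, so I reckoned J at 5.0 d as 29.4%.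

On the candidate steps J comes from G + Z, and no step leads from L or E back to Z. I took the 29.1% of the charge that had become J as the share going to J, the route's selectivity. Dividing the tail by that share gave the pool, the part of the charge still on its way to J or L: 0.878%. That caps any gain in ochre, and it lay below the 2 points threshold, so I committed to "none" and about 29.7% after waiting. Heat was a guess, and I gave it the same figure.

The weak link was the 40.0 h reading, which enters both rates. Lowered by one standard deviation, it gives a pool of 2.02%, just over the threshold, so my "none" held on the central figure but was open on that one reading.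

The forecast differed from my reckoning. It gave 30% now, south-east as best, 35% after north-east and 34.5% after west: “Adding G raises the partition towards J for the remaining X, so it should gain most”.

The flask gave 29.4%, with best none, 29.5% after north-east and 29.6% after west. South-east gained 0.29 points.

    X + G ⇌ D (K = 110 M⁻¹, k = 0.0950 M⁻¹ min⁻¹, Ea = 76.0 kJ mol⁻¹, ΔH = −10.0 kJ mol⁻¹)
    G + Z → J (k = 0.360 M⁻¹ min⁻¹, Ea = 54.0 kJ mol⁻¹)
    X → Z (k = 0.00160 min⁻¹, Ea = 110 kJ mol⁻¹)
    G + L ⇌ E (K = 110 M⁻¹, k = 3.00 M⁻¹ min⁻¹, Ea = 50.0 kJ mol⁻¹, ΔH = −39.0 kJ mol⁻¹)
    Z → L (k = 0.00500 min⁻¹, Ea = 101 kJ mol⁻¹)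
    (constants at 50 °C)

At 120 h the flask held X, D and Z together at 0.770% of the charge, and that simulated pool stood below the threshold. The neighbour charged with 2.5 mM of X reached 38.1% J. Its X, D and Z came to 1.55%, and at that share its tail was 0.59 points.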